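**Plan**

- Retrosynthesis: the ester C–O bond at C3 and the two benzyl ethers are cut first. C4=O is taken back to the carbinol and the C3–C4 bond of ring C is cut as a pinacol, which opens ring C to a dialdehyde. Last, the O1–C2 aryl ether bond is cut to a phloroglucinaldehyde and a mandelate.
- Enabling feature: C3 and C4 are adjacent and both carry oxygen; C4 sits on ring A and C3 is tied to it through C2 and O1, so both can be aldehyde carbons of one molecule.
- Forward: ring A is bought; O1–C2 is joined by Mitsunobu etherification; both termini are brought to the aldehyde level; ring C closes by SmI2 coupling (C3–C4); then C4 oxidation, C3 acylation and debenzylation.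
- Stereochemistry: C2 comes from methyl (S)-mandelate with inversion; C3 is set in the ring closure, trans to the C2 phenyl; the side-chain centre is bought with (R)-2-methylbutanoic acid.

Key step: step 5

Remark: C3 is 3S in the diol and 3R in the ketone and the target. The spatial arrangement is the same; only the CIP ranking of C2 against C4 changes.

**Step 1**
Reactants: 1 2,4,6-trihydroxybenzaldehyde
Product: 2 2,4-bis(benzyloxy)-6-hydroxybenzaldehyde
Conditions: BnBr (2.05 equiv), K2CO3 (2.2 equiv), DMF, 0 °C to rt
Reagents that add atoms: benzyl bromide, BrCc1ccccc1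
Why: Williamson etherification with two equivalents of bromide should alkylate the para hydroxyl and one ortho hydroxyl, while the last ortho hydroxyl, hydrogen-bonded to the formyl oxygen, is far less nucleophilic and stays free.

**Step 2**
Reactants: 2 2,4-bis(benzyloxy)-6-hydroxybenzaldehyde; 3 methyl (S)-mandelate
Product: 4 methyl (2R)-2-[3,5-bis(benzyloxy)-2-formylphenoxy]-2-phenylacetate
Conditions: PPh3, DIAD, THF, 0 °C to rt
Reagents that add atoms: none
Why: In this Mitsunobu etherification the acidic salicylaldehyde-type phenol displaces the oxyphosphonium of the α-hydroxy ester in an SN2 step, so the (S)-carbinol is inverted to the (R)-aryl ether that becomes C2, the neighbouring ester group disfavouring ionisation.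

**Step 3**
Reactants: 4 methyl (2R)-2-[3,5-bis(benzyloxy)-2-formylphenoxy]-2-phenylacetate
Product: 5 (2R)-2-[3,5-bis(benzyloxy)-2-(hydroxymethyl)phenoxy]-2-phenylethan-1-ol
Conditions: LiAlH4, THF, 0 °C; then H2O, aq NaOH work-up
Reagents that add atoms: none
Why: Hydride reduction of the ester and the aldehyde by LiAlH4 at 0 °C is faster than enolisation of the ester, so the benzylic stereocentre should be carried through unchanged, and the basic work-up spares the acid-labile trialkoxybenzyl alcohol.

**Step 4**
Reactants: 5 (2R)-2-[3,5-bis(benzyloxy)-2-(hydroxymethyl)phenoxy]-2-phenylethan-1-ol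
Product: 6 2,4-bis(benzyloxy)-6-[(1R)-2-oxo-1-phenylethoxy]benzaldehyde
Conditions: Dess–Martin periodinane (2.5 equiv), NaHCO3, CH2Cl2, 0 °C; filtered through a short pad, concentrated cold and used at once
Reagents that add atoms: none
Why: Dess–Martin oxidation of both primary alcohols under bicarbonate-buffered, non-basic conditions is the usual way to aldehydes with an enolisable α-stereocentre, so the α-aryloxy benzylic centre should keep its configuration if the crude dialdehyde is taken on immediately.

**Step 5**
Reactants: 6 2,4-bis(benzyloxy)-6-[(1R)-2-oxo-1-phenylethoxy]benzaldehyde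
Product: 7 (2R,3S,4S)-5,7-bis(benzyloxy)-2-phenylchroman-3,4-diol
Conditions: SmI2 (2.5 equiv, 0.1 M in THF), t-BuOH (2 equiv), THF, −78 °C to rt, slow addition of 6 to a final 0.01 M
Reagents that add atoms: none
Why: Divalent samarium reduces the conjugated aryl aldehyde first, and the samarium-bound benzylic ketyl at C4 adds to the samarium-activated α-aryloxy aldehyde carbon C3, after which a second electron and protonation by t-BuOH give the diol (collapse of a samarium-bridged diketyl is the equivalent alternative). The closest known reaction type is the SmI2 pinacol cyclisation of 1,6-dialdehydes, α-alkoxy ones included, to cis-cyclohexane-1,2-diols. Ring C closes in a 6-exo-trig mode by formation of the C3–C4 bond. Trivalent samarium bridging the two oxygen atoms makes the diol cis, and the peri benzyloxy group at C5 forces the C4–O bond pseudoaxial in the half-chair, which fixes C4 as 4S relative to C3. With the C2 phenyl equatorial, the C3–O bond that is cis to a pseudoaxial C4–O bond is equatorial and therefore trans to phenyl, so the 2R centre sets C3 as 3S. The step needs ring closure to outrun aryloxide loss from a ketyl at C3 and intermolecular coupling, which the easier reduction of the aryl aldehyde, the short tether, −78 °C and high dilution should secure.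

**Step 6**
Reactants: 7 (2R,3S,4S)-5,7-bis(benzyloxy)-2-phenylchroman-3,4-diol
Product: 8 (2R,3R)-5,7-bis(benzyloxy)-3-hydroxy-2-phenylchroman-4-one
Conditions: DDQ (1.1 equiv), 1,4-dioxane, rt
Reagents that add atoms: none
Why: DDQ oxidation of an electron-rich benzylic alcohol proceeds by hydride abstraction only at C4, whose cation is stabilised by the ortho and para alkoxy groups of ring A, so the non-benzylic C3 carbinol, the benzyl ethers and C2 should stay untouched and C3 keeps its arrangement.

**Step 7**
Reactants: 8 (2R,3R)-5,7-bis(benzyloxy)-3-hydroxy-2-phenylchroman-4-one; 9 (R)-2-methylbutanoic acid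
Product: 10 (2R,3R)-5,7-bis(benzyloxy)-4-oxo-2-phenylchroman-3-yl (2R)-2-methylbutanoate
Conditions: DCC, DMAP (0.1 equiv), CH2Cl2, 0 °C to rt
Reagents that add atoms: none
Why: Steglich esterification of the equatorial secondary alcohol with only catalytic DMAP at low temperature should epimerise neither the α-centre of the acid nor C2 and C3 of the flavanone.

**Step 8**
Reactants: 10 (2R,3R)-5,7-bis(benzyloxy)-4-oxo-2-phenylchroman-3-yl (2R)-2-methylbutanoate
Product: 11 (2R,3R)-5,7-dihydroxy-4-oxo-2-phenylchroman-3-yl (2R)-2-methylbutanoate
Conditions: H2 (1 atm), 10% Pd/C, EtOAc, rt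
Reagents that add atoms: none
Why: Catalytic hydrogenolysis of the two aryl benzyl ethers is much faster than cleavage of the cyclic C2–O1 benzylic ether or reduction of the aryl ketone, so the ester and all three stereocentres should survive.

**Compound list**

1 | 2,4,6-trihydroxybenzaldehyde | O=Cc1c(O)cc(O)cc1O | starting material
2 | 2,4-bis(benzyloxy)-6-hydroxybenzaldehyde | O=Cc1c(O)cc(OCc2ccccc2)cc1OCc1ccccc1 | intermediate
3 | methyl (S)-mandelate | COC(=O)[C@@H](O)c1ccccc1 | starting material
4 | methyl (2R)-2-[3,5-bis(benzyloxy)-2-formylphenoxy]-2-phenylacetate | COC(=O)[C@H](Oc1cc(OCc2ccccc2)cc(OCc2ccccc2)c1C=O)c1ccccc1 | intermediate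
5 | (2R)-2-[3,5-bis(benzyloxy)-2-(hydroxymethyl)phenoxy]-2-phenylethan-1-ol | OC[C@H](Oc1cc(OCc2ccccc2)cc(OCc2ccccc2)c1CO)c1ccccc1 | intermediate
6 | 2,4-bis(benzyloxy)-6-[(1R)-2-oxo-1-phenylethoxy]benzaldehyde | O=C[C@H](Oc1cc(OCc2ccccc2)cc(OCc2ccccc2)c1C=O)c1ccccc1 | intermediate
7 | (2R,3S,4S)-5,7-bis(benzyloxy)-2-phenylchroman-3,4-diol | O[C@H]1[C@@H](O)c2c(OCc3ccccc3)cc(OCc3ccccc3)cc2O[C@@H]1c1ccccc1 | intermediate
8 | (2R,3R)-5,7-bis(benzyloxy)-3-hydroxy-2-phenylchroman-4-one | O[C@H]1C(=O)c2c(OCc3ccccc3)cc(OCc3ccccc3)cc2O[C@@H]1c1ccccc1 | intermediate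
9 | (R)-2-methylbutanoic acid | CC[C@@H](C)C(=O)O | starting material
10 | (2R,3R)-5,7-bis(benzyloxy)-4-oxo-2-phenylchroman-3-yl (2R)-2-methylbutanoate | CC[C@@H](C)C(=O)O[C@H]1C(=O)c2c(OCc3ccccc3)cc(OCc3ccccc3)cc2O[C@@H]1c1ccccc1 | intermediate
11 | (2R,3R)-5,7-dihydroxy-4-oxo-2-phenylchroman-3-yl (2R)-2-methylbutanoate | CC[C@@H](C)C(=O)O[C@H]1C(=O)c2c(O)cc(O)cc2O[C@@H]1c1ccccc1 | target

**Step count**

Total steps: 8. Longest linear sequence: 8 steps (1 to 11).

**Steps most likely to fail**

Step 5. The ring closure may be overtaken by loss of the aryloxide from a ketyl formed at C3, by intermolecular coupling of the aryl aldehyde, or it may close with poor facial selectivity at C3. The fallback sets out from dialdehyde 6 and forms the same C3–C4 bond by olefin metathesis, bringing in the oxygen atoms afterwards. Both formyl groups would be methylenated under non-basic Takai–Lombardo conditions (Zn, CH2Br2, TiCl4, THF) to the diene 1,5-bis(benzyloxy)-2-ethenyl-3-{[(1S)-1-phenylprop-2-en-1-yl]oxy}benzene F1. Ring-closing metathesis with the second-generation Grubbs catalyst in CH2Cl2 should then give (2S)-5,7-bis(benzyloxy)-2-phenyl-2H-chromene F2, with the spatial arrangement at C2 unchanged. Upjohn dihydroxylation (catalytic OsO4, N-methylmorpholine N-oxide, acetone–water) should add to the face opposite the C2 phenyl and return to the route at diol 7.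

Step 4. Configuration at the benzylic α-carbon may erode through enolisation of the α-aryloxy aldehyde during oxidation, filtration or storage, and the trialkoxybenzyl alcohol may ionise under the acetic acid released. The fallback sets out from diol 5 and separates the two oxidations so that the labile aldehyde is never isolated. MnO2 in CH2Cl2 should oxidise only the benzylic alcohol to the stable, purifiable 2,4-bis(benzyloxy)-6-[(1R)-2-hydroxy-1-phenylethoxy]benzaldehyde F3. The remaining primary alcohol would then be oxidised by a Swern reaction ((COCl)2, DMSO, Et3N, THF, −78 °C), and the cold mixture transferred directly into SmI2 and t-BuOH in THF at −78 °C. Dialdehyde 6 is then formed and consumed in one flask, and the sequence comes back to the route at diol 7.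

Step 6. The oxidant may fail to discriminate fully between the two carbinols, cleave the cis-glycol, or attack the benzyl ethers. The fallback sets out from diol 7 and reverses the order of acylation and oxidation. The equatorial C3 hydroxyl, more accessible than the pseudoaxial C4 hydroxyl shielded by the peri benzyloxy group, would be esterified first with one equivalent of acid 9 (DCC, catalytic DMAP, CH2Cl2, −20 °C) to give (2R,3S,4S)-5,7-bis(benzyloxy)-4-hydroxy-2-phenylchroman-3-yl (2R)-2-methylbutanoate F4. The single remaining alcohol would then be oxidised with Dess–Martin periodinane (NaHCO3, CH2Cl2), so no free diol meets an oxidant, and the sequence comes back to the route at ketone 10.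

**Further compounds**

F1 | step 5 | 1,5-bis(benzyloxy)-2-ethenyl-3-{[(1S)-1-phenylprop-2-en-1-yl]oxy}benzene | C=C[C@H](Oc1cc(OCc2ccccc2)cc(OCc2ccccc2)c1C=C)c1ccccc1
F2 | step 5 | (2S)-5,7-bis(benzyloxy)-2-phenyl-2H-chromene | C1=Cc2c(OCc3ccccc3)cc(OCc3ccccc3)cc2O[C@@H]1c1ccccc1
F3 | step 4 | 2,4-bis(benzyloxy)-6-[(1R)-2-hydroxy-1-phenylethoxy]benzaldehyde | OC[C@H](Oc1cc(OCc2ccccc2)cc(OCc2ccccc2)c1C=O)c1ccccc1
F4 | step 6 | (2R,3S,4S)-5,7-bis(benzyloxy)-4-hydroxy-2-phenylchroman-3-yl (2R)-2-methylbutanoate | CC[C@@H](C)C(=O)O[C@H]1[C@@H](O)c2c(OCc3ccccc3)cc(OCc3ccccc3)cc2O[C@@H]1c1ccccc1
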